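**Retrosynthetic overview**
1. Structural basis: the γ-lactone carries the benzylic carbon C7'' (to ring C) on C3 and the benzylic carbon C7' (to ring A) on C4, trans to each other. This is the vicinal pattern left when a nucleophile and then an electrophile are added across C3=C4 of a butenolide.
2. Late disconnection: C7–C8 of the ring-A side chain, by a catalyst-controlled anti-allylboration of O-benzylvanillin (ring B) with an E-allylboronate grown from a formyl group placed ortho to the ring-A phenol. C9–OH comes from cleavage of the vinyl group.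
3. Key disconnection: C4–C7' and C3–C7'' in one flask on (5R)-5-menthyloxyfuran-2(5H)-one, with the lithiated ring-A dithiane as nucleophile and the ring-C benzyl bromide as electrophile. The dithiane carbon becomes C7' and the acetal carbon C5 becomes the lactone OCH2.
4. Ring order: the five-membered oxygen ring is present from the furfural-derived butenolide and is only re-closed as the γ-lactone once the auxiliary is removed. No other ring is formed, and rings A, B and C all come from vanillin.

Key step: step 8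

Locants: lactone O1, C2(=O), C3, C4, C5; C7'/ring A on C4; C7''/ring C on C3; side chain C7 (CHOH, ring B), C8 (CH), C9 (CH2OH). The target is (3R,4R,7R,8R), and the C7/C8 relation is the anti relation of an E-allylboronate addition.
Assumption: the E-boronate fixes only the anti relation, so a chiral phosphoric acid is added for absolute control. Its (R)-enantiomer is taken to direct the allyl group to the Re face of an aryl aldehyde, the sense established for allyl and E-crotyl pinacol boronates; if the γ-aryl boronate showed the opposite sense, the (S)-acid would be used.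

**Step 1**
Reactants: 1 furfural
Product: 3 5-hydroxyfuran-2(5H)-one (racemic), via furan endoperoxide 2 (not isolated)
Conditions: O2, methylene blue (cat.), MeOH, hν (visible), rt
Reagents that add atoms: oxygen, O=O
Why: Dye-sensitised singlet-oxygen [4+2] cycloaddition to the furan (furan photo-oxygenation) gives the endoperoxide, whose methanolysis expels the formyl carbon as methyl formate and leaves the pseudo-acid; its hemiacetal centre needs no control.

**Step 2**
Reactants: 3 5-hydroxyfuran-2(5H)-one; 4 (1R,2S,5R)-(−)-menthol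
Product: 6 (5R)-5-[(1R,2S,5R)-menthyloxy]furan-2(5H)-one, via (5S)-acetal epimer 5 (not isolated)
Conditions: CSA (cat.), toluene, reflux, Dean–Stark; crystallisation from petroleum ether, mother liquor re-equilibrated with TsOH (cat.) and recrystallised
Reagents that add atoms: none
Why: Acid-catalysed acetalisation of the pseudo-acid gives both C5 epimers, which interconvert through the oxocarbenium ion, so the acetal centre is set by crystallisation of the less soluble (5R) epimer (crystallisation-induced epimerisation).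

**Step 3**
Reactants: 7 vanillin
Product: 8 4-(1,3-dithian-2-yl)-2-methoxyphenol
Conditions: HS(CH2)3SH, BF3·OEt2 (cat.), CH2Cl2, 0 °C → rt
Reagents that add atoms: propane-1,3-dithiol, SCCCS
Why: Lewis acid-catalysed dithioacetalisation of an aryl aldehyde, which tolerates the free phenol.

**Step 4**
Reactants: 8 4-(1,3-dithian-2-yl)-2-methoxyphenol
Product: 9 2-(4-tert-butyldimethylsilyloxy-3-methoxyphenyl)-1,3-dithiane
Conditions: TBSCl, imidazole, DMF, rt
Reagents that add atoms: tert-butyldimethylsilyl chloride, CC(C)(C)[Si](C)(C)Cl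
Why: Imidazole-promoted silylation of the phenol masks the acidic OH before lithiation and stays orthogonal to the benzyl ether used on ring C.

**Step 5**
Reactants: 7 vanillin
Product: 10 4-benzyloxy-3-methoxybenzaldehyde (O-benzylvanillin)
Conditions: BnBr, K2CO3, DMF, rt
Reagents that add atoms: benzyl bromide, BrCc1ccccc1
Why: Williamson etherification of the phenoxide; the product serves both as precursor of the ring-C bromide and as the ring-B aldehyde of step 15.

**Step 6**
Reactants: 10 4-benzyloxy-3-methoxybenzaldehyde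
Product: 11 4-benzyloxy-3-methoxybenzyl alcohol
Conditions: NaBH4, MeOH, 0 °C
Reagents that add atoms: none
Why: Borohydride reduction of an aryl aldehyde to the benzylic alcohol.

**Step 7**
Reactants: 11 4-benzyloxy-3-methoxybenzyl alcohol
Product: 12 4-benzyloxy-3-methoxybenzyl bromide
Conditions: PBr3, Et2O, 0 °C
Reagents that add atoms: phosphorus tribromide, BrP(Br)Br
Why: Activation of the benzylic alcohol as a phosphite and SN2 displacement by bromide; the electron-rich bromide is used soon after preparation.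

**Step 8**
Reactants: 9 2-(4-tert-butyldimethylsilyloxy-3-methoxyphenyl)-1,3-dithiane; 6 (5R)-5-[(1R,2S,5R)-menthyloxy]furan-2(5H)-one; 12 4-benzyloxy-3-methoxybenzyl bromide
Product: 15 (3R,4R,5R)-3-(4-benzyloxy-3-methoxybenzyl)-4-[2-(4-tert-butyldimethylsilyloxy-3-methoxyphenyl)-1,3-dithian-2-yl]-5-[(1R,2S,5R)-menthyloxy]dihydrofuran-2(3H)-one, via 2-lithio-1,3-dithiane 13 (not isolated), via lithium enolate 14 (not isolated)
Conditions: 9, n-BuLi, THF, −78 °C; 6, THF, −78 °C; then 12, DMPU, −78 °C → rt
Reagents that add atoms: none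
Why: n-BuLi removes the doubly sulfur-stabilised benzylic proton of 9, the soft delocalised carbanion 13 adds 1,4 to C4 of the γ-alkoxybutenolide 6, and the lithium enolate 14 is C-benzylated at C3 by the reactive bromide 12 once DMPU loosens the aggregates. The closest known reaction type is the tandem conjugate addition–enolate alkylation of lithiated aryl dithioacetals on 2(5H)-furanones, as used for dibenzylbutyrolactone lignans. No ring is closed; the five-membered acetal-lactone is carried through unchanged. C4 is set by 1,2-induction from the C5 acetal centre, the nucleophile entering on the face opposite the menthyloxy group, and C3 is then set by the bulky C4 dithianyl group, the bromide entering trans to it, so the all-trans (3R,4R,5R) isomer is expected. The step needs 1,4- over 1,2-addition (secured by the charge-delocalised 2-aryldithianyl anion at low temperature), C-mono-alkylation over O-alkylation (benzylic bromide, polar cosolvent, crowded C3), and an intact acetal, which is safe because the enolate carbon has no β-leaving group.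

**Step 9**
Reactants: 15 key adduct
Product: 16 (3R,4R,5R)-3-(4-benzyloxy-3-methoxybenzyl)-4-(4-tert-butyldimethylsilyloxy-3-methoxybenzyl)-5-[(1R,2S,5R)-menthyloxy]dihydrofuran-2(3H)-one
Conditions: NiCl2·6H2O, NaBH4, MeOH/THF, 0 °C
Reagents that add atoms: none
Why: Nickel boride (Ni2B) formed in the flask hydrogenolyses the two benzylic C–S bonds (reductive desulfurisation) without touching the benzyl ether or the acetal-lactone; any aryl silyl ether lost here converges in step 10.

**Step 10**
Reactants: 16 desulfurised acetal-lactone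
Product: 19 (3R,4R)-3-(4-benzyloxy-3-methoxybenzyl)-4-(4-hydroxy-3-methoxybenzyl)dihydrofuran-2(3H)-one, via formyl acid 17 (not isolated), via hydroxy acid 18 (not isolated)
Conditions: KOH, NaBH4, EtOH/H2O/THF, 0 °C → rt; then 2 M HCl to pH 1, rt
Reagents that add atoms: potassium hydroxide, [K+].[OH-] (its oxygen can remain in the carboxyl group after relactonisation)
Why: Saponification of the pseudo-ester opens the ring and the C5 hemiacetal expels mentholate to give aldehyde 17, which borohydride reduces at once so that C4 has little time to epimerise; hydroxide also cleaves the aryl silyl ether, and acid closes hydroxy acid 18 to the γ-lactone (lactonisation) with the carbonyl still next to C3.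

**Step 11**
Reactants: 19 ring-A phenol lactone
Product: 21 (3R,4R)-3-(4-benzyloxy-3-methoxybenzyl)-4-(3-formyl-4-hydroxy-5-methoxybenzyl)dihydrofuran-2(3H)-one, via hydroxymethyl phenol 20 (not isolated)
Conditions: MgCl2, Et3N, (CH2O)n, MeCN, reflux; aq. HCl work-up
Reagents that add atoms: formaldehyde (from paraformaldehyde), C=O
Why: Casnati–Skattebøl ortho-formylation: the magnesium phenoxide delivers formaldehyde to the only free ortho position (C5 of ring A) and a second formaldehyde oxidises the hydroxymethyl intermediate by hydride transfer; ring C is inert as its benzyl ether and the simple lactone is not enolised by MgCl2/Et3N.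

**Step 12**
Reactants: 21 salicylaldehyde lactone
Product: 22 (3R,4R)-3-(4-benzyloxy-3-methoxybenzyl)-4-(4-benzyloxy-3-formyl-5-methoxybenzyl)dihydrofuran-2(3H)-one
Conditions: BnBr, K2CO3, DMF, rt → 50 °C
Reagents that add atoms: benzyl bromide, BrCc1ccccc1
Why: Williamson etherification of the only phenol, which blocks ortho-quinone methide chemistry and boron chelation in the following steps; carbonate is too weak to enolise the lactone.

**Step 13**
Reactants: 22 O-benzyl aldehyde
Product: 24 (3R,4R)-4-[3-(1-acetoxyprop-2-enyl)-4-benzyloxy-5-methoxybenzyl]-3-(4-benzyloxy-3-methoxybenzyl)dihydrofuran-2(3H)-one (both carbinol epimers), via bromomagnesium alkoxide 23 (not isolated)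
Conditions: CH2=CHMgBr (1.2 equiv), THF, −78 °C; then Ac2O, DMAP (cat.), −78 °C → rt
Reagents that add atoms: vinylmagnesium bromide, C=C[Mg]Br; acetic anhydride, CC(=O)OC(C)=O
Why: Grignard addition to the aldehyde is far faster than attack on the lactone at −78 °C, and the alkoxide is acetylated in the same flask; the new carbinol centre is lost in step 14, so its configuration is irrelevant.

**Step 14**
Reactants: 24 allylic acetate
Product: 25 (3R,4R)-3-(4-benzyloxy-3-methoxybenzyl)-4-{4-benzyloxy-3-methoxy-5-[(E)-3-(4,4,5,5-tetramethyl-1,3,2-dioxaborolan-2-yl)prop-1-enyl]benzyl}dihydrofuran-2(3H)-one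
Conditions: B2pin2, Pd2(dba)3 (cat.), DMSO, 50 °C
Reagents that add atoms: bis(pinacolato)diboron, CC1(C)OB(OC1(C)C)B1OC(C)(C)C(C)(C)O1
Why: Zerovalent palladium ionises the allylic acetate to a syn π-allyl complex, which transmetalates with B2pin2 and couples at the unsubstituted terminus (Miyaura-type allylic borylation), so both carbinol epimers should converge on the linear E-allylboronate.

**Step 15**
Reactants: 25 E-allylboronate; 10 4-benzyloxy-3-methoxybenzaldehyde
Product: 27 (3R,4R)-3-(4-benzyloxy-3-methoxybenzyl)-4-{4-benzyloxy-3-[(1R,2S)-1-(4-benzyloxy-3-methoxyphenyl)-1-hydroxybut-3-en-2-yl]-5-methoxybenzyl}dihydrofuran-2(3H)-one, via pinacol borate ester 26 (not isolated)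
Conditions: (R)-TRIP [(R)-3,3'-bis(2,4,6-triisopropylphenyl)-1,1'-binaphthyl-2,2'-diyl hydrogen phosphate] (10 mol %), 4 Å molecular sieves, toluene, −30 → 0 °C; aq. NaHCO3 work-up
Reagents that add atoms: none
Why: Chiral phosphoric acid-catalysed allylboration through a closed chair transition state (Zimmerman–Traxler): the E geometry of 25 places the γ-aryl group equatorial and fixes the anti C7/C8 relation, while the (R)-acid, hydrogen-bonded to a boronate oxygen and the formyl hydrogen, should direct attack to the Re face of 10 and set C7 as R (C8 is S in this alkene and R after vinyl cleavage), independently of the remote lactone centres.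

**Step 16**
Reactants: 27 homoallylic alcohol
Product: 29 (3R,4R)-3-(4-benzyloxy-3-methoxybenzyl)-4-{4-benzyloxy-3-[(1R,2R)-1-(4-benzyloxy-3-methoxyphenyl)-1,3-dihydroxypropan-2-yl]-5-methoxybenzyl}dihydrofuran-2(3H)-one, via secondary ozonide 28 (not isolated)
Conditions: O3, CH2Cl2, −78 °C, stopped at first excess of ozone; then NaBH4, MeOH, −78 → 0 °C
Reagents that add atoms: ozone, [O-][O+]=O
Why: Ozonolysis of the only alkene with borohydride reduction of the ozonide turns the vinyl group into the C9 hydroxymethyl group; the cold reductive work-up keeps the α-aryl aldehyde from accumulating, so C8 should not epimerise, and the lactone is reduced far more slowly than the ozonide.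

**Step 17**
Reactants: 29 tri-O-benzyl diol
Product: 30 (3R,4R)-4-{3-[(1R,2R)-1,3-dihydroxy-1-(4-hydroxy-3-methoxyphenyl)propan-2-yl]-4-hydroxy-5-methoxybenzyl}-3-(4-hydroxy-3-methoxybenzyl)dihydrofuran-2(3H)-one (CNP0109231.2)
Conditions: H2 (1 atm), Pd/C (10 %), EtOAc/EtOH, rt, stopped after uptake of three equivalents
Reagents that add atoms: none
Why: Palladium-catalysed hydrogenolysis cleaves the three aryl benzyl ethers much faster than the secondary benzylic C7–OH under neutral conditions and touches none of the four stereocentres.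

**Compound list**
1 | furfural | O=Cc1ccco1 | starting material
2 | 2,3,7-trioxabicyclo[2.2.1]hept-5-ene-1-carbaldehyde (furan endoperoxide) | O=CC12C=CC(OO1)O2 | intermediate (not isolated)
3 | 5-hydroxyfuran-2(5H)-one (racemic) | O=C1C=CC(O)O1 | intermediate
4 | (1R,2S,5R)-(−)-menthol | O[C@@H]1C[C@H](C)CC[C@H]1C(C)C | starting material
5 | (5S)-5-[(1R,2S,5R)-menthyloxy]furan-2(5H)-one | O=C1O[C@H](O[C@@H]2C[C@H](C)CC[C@H]2C(C)C)C=C1 | intermediate (not isolated)
6 | (5R)-5-[(1R,2S,5R)-menthyloxy]furan-2(5H)-one | O=C1O[C@@H](O[C@@H]2C[C@H](C)CC[C@H]2C(C)C)C=C1 | intermediate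
7 | vanillin | COc1cc(C=O)ccc1O | starting material
8 | 4-(1,3-dithian-2-yl)-2-methoxyphenol | COc1cc(C2SCCCS2)ccc1O | intermediate
9 | 2-(4-tert-butyldimethylsilyloxy-3-methoxyphenyl)-1,3-dithiane | COc1cc(C2SCCCS2)ccc1O[Si](C)(C)C(C)(C)C | intermediate
10 | 4-benzyloxy-3-methoxybenzaldehyde | COc1cc(C=O)ccc1OCc1ccccc1 | intermediate
11 | 4-benzyloxy-3-methoxybenzyl alcohol | COc1cc(CO)ccc1OCc1ccccc1 | intermediate
12 | 4-benzyloxy-3-methoxybenzyl bromide | COc1cc(CBr)ccc1OCc1ccccc1 | intermediate
13 | 2-lithio-2-(4-tert-butyldimethylsilyloxy-3-methoxyphenyl)-1,3-dithiane | COc1cc(C2([Li])SCCCS2)ccc1O[Si](C)(C)C(C)(C)C | intermediate (not isolated)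
14 | lithium enolate of (4R,5R)-4-(2-aryl-1,3-dithian-2-yl)-5-menthyloxydihydrofuran-2(3H)-one | [Li]OC1=C[C@@H](C2(c3ccc(O[Si](C)(C)C(C)(C)C)c(OC)c3)SCCCS2)[C@H](O[C@@H]2C[C@H](C)CC[C@H]2C(C)C)O1 | intermediate (not isolated)
15 | (3R,4R,5R)-3-(4-benzyloxy-3-methoxybenzyl)-4-[2-(4-tert-butyldimethylsilyloxy-3-methoxyphenyl)-1,3-dithian-2-yl]-5-[(1R,2S,5R)-menthyloxy]dihydrofuran-2(3H)-one | COc1cc(C[C@H]2C(=O)O[C@@H](O[C@@H]3C[C@H](C)CC[C@H]3C(C)C)[C@@H]2C2(c3ccc(O[Si](C)(C)C(C)(C)C)c(OC)c3)SCCCS2)ccc1OCc1ccccc1 | intermediate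
16 | (3R,4R,5R)-3-(4-benzyloxy-3-methoxybenzyl)-4-(4-tert-butyldimethylsilyloxy-3-methoxybenzyl)-5-[(1R,2S,5R)-menthyloxy]dihydrofuran-2(3H)-one | COc1cc(C[C@H]2C(=O)O[C@@H](O[C@@H]3C[C@H](C)CC[C@H]3C(C)C)[C@@H]2Cc2ccc(O[Si](C)(C)C(C)(C)C)c(OC)c2)ccc1OCc1ccccc1 | intermediate
17 | (2R,3R)-2-(4-benzyloxy-3-methoxybenzyl)-3-(4-tert-butyldimethylsilyloxy-3-methoxybenzyl)-4-oxobutanoic acid (potassium salt in the flask) | COc1cc(C[C@@H](C(=O)O)[C@H](C=O)Cc2ccc(O[Si](C)(C)C(C)(C)C)c(OC)c2)ccc1OCc1ccccc1 | intermediate (not isolated)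
18 | (2R,3R)-2-(4-benzyloxy-3-methoxybenzyl)-4-hydroxy-3-(4-hydroxy-3-methoxybenzyl)butanoic acid | COc1cc(C[C@@H](C(=O)O)[C@H](CO)Cc2ccc(O)c(OC)c2)ccc1OCc1ccccc1 | intermediate (not isolated)
19 | (3R,4R)-3-(4-benzyloxy-3-methoxybenzyl)-4-(4-hydroxy-3-methoxybenzyl)dihydrofuran-2(3H)-one | COc1cc(C[C@H]2C(=O)OC[C@@H]2Cc2ccc(O)c(OC)c2)ccc1OCc1ccccc1 | intermediate
20 | (3R,4R)-3-(4-benzyloxy-3-methoxybenzyl)-4-[4-hydroxy-3-(hydroxymethyl)-5-methoxybenzyl]dihydrofuran-2(3H)-one (magnesium phenoxide in the flask) | COc1cc(C[C@H]2C(=O)OC[C@@H]2Cc2cc(CO)c(O)c(OC)c2)ccc1OCc1ccccc1 | intermediate (not isolated)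
21 | (3R,4R)-3-(4-benzyloxy-3-methoxybenzyl)-4-(3-formyl-4-hydroxy-5-methoxybenzyl)dihydrofuran-2(3H)-one | COc1cc(C[C@H]2C(=O)OC[C@@H]2Cc2cc(OC)c(O)c(C=O)c2)ccc1OCc1ccccc1 | intermediate
22 | (3R,4R)-3-(4-benzyloxy-3-methoxybenzyl)-4-(4-benzyloxy-3-formyl-5-methoxybenzyl)dihydrofuran-2(3H)-one | COc1cc(C[C@H]2C(=O)OC[C@@H]2Cc2cc(OC)c(OCc3ccccc3)c(C=O)c2)ccc1OCc1ccccc1 | intermediate
23 | bromomagnesium 1-aryl-prop-2-en-1-olate of 22 (both carbinol epimers) | COc1cc(C[C@H]2C(=O)OC[C@@H]2Cc2cc(OC)c(OCc3ccccc3)c(C(O[Mg]Br)C=C)c2)ccc1OCc1ccccc1 | intermediate (not isolated)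
24 | (3R,4R)-4-[3-(1-acetoxyprop-2-enyl)-4-benzyloxy-5-methoxybenzyl]-3-(4-benzyloxy-3-methoxybenzyl)dihydrofuran-2(3H)-one (both carbinol epimers) | COc1cc(C[C@H]2C(=O)OC[C@@H]2Cc2cc(OC)c(OCc3ccccc3)c(C(OC(C)=O)C=C)c2)ccc1OCc1ccccc1 | intermediate
25 | (3R,4R)-3-(4-benzyloxy-3-methoxybenzyl)-4-{4-benzyloxy-3-methoxy-5-[(E)-3-(4,4,5,5-tetramethyl-1,3,2-dioxaborolan-2-yl)prop-1-enyl]benzyl}dihydrofuran-2(3H)-one | COc1cc(C[C@H]2C(=O)OC[C@@H]2Cc2cc(OC)c(OCc3ccccc3)c(/C=C/CB3OC(C)(C)C(C)(C)O3)c2)ccc1OCc1ccccc1 | intermediate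
26 | pinacol borate ester of alcohol 27 | COc1cc(C[C@H]2C(=O)OC[C@@H]2Cc2cc(OC)c(OCc3ccccc3)c([C@H](C=C)[C@@H](OB3OC(C)(C)C(C)(C)O3)c3ccc(OCc4ccccc4)c(OC)c3)c2)ccc1OCc1ccccc1 | intermediate (not isolated)
27 | (3R,4R)-3-(4-benzyloxy-3-methoxybenzyl)-4-{4-benzyloxy-3-[(1R,2S)-1-(4-benzyloxy-3-methoxyphenyl)-1-hydroxybut-3-en-2-yl]-5-methoxybenzyl}dihydrofuran-2(3H)-one | COc1cc(C[C@H]2C(=O)OC[C@@H]2Cc2cc(OC)c(OCc3ccccc3)c([C@H](C=C)[C@@H](O)c3ccc(OCc4ccccc4)c(OC)c3)c2)ccc1OCc1ccccc1 | intermediate
28 | 1,2,4-trioxolane (secondary ozonide) of 27, trioxolane carbon unassigned | COc1cc(C[C@H]2C(=O)OC[C@@H]2Cc2cc(OC)c(OCc3ccccc3)c([C@H](C3OCOO3)[C@@H](O)c3ccc(OCc4ccccc4)c(OC)c3)c2)ccc1OCc1ccccc1 | intermediate (not isolated)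
29 | (3R,4R)-3-(4-benzyloxy-3-methoxybenzyl)-4-{4-benzyloxy-3-[(1R,2R)-1-(4-benzyloxy-3-methoxyphenyl)-1,3-dihydroxypropan-2-yl]-5-methoxybenzyl}dihydrofuran-2(3H)-one | COc1cc(C[C@H]2C(=O)OC[C@@H]2Cc2cc(OC)c(OCc3ccccc3)c([C@H](CO)[C@@H](O)c3ccc(OCc4ccccc4)c(OC)c3)c2)ccc1OCc1ccccc1 | intermediate
30 | (3R,4R)-4-{3-[(1R,2R)-1,3-dihydroxy-1-(4-hydroxy-3-methoxyphenyl)propan-2-yl]-4-hydroxy-5-methoxybenzyl}-3-(4-hydroxy-3-methoxybenzyl)dihydrofuran-2(3H)-one | COc1cc(C[C@H]2C(=O)OC[C@@H]2Cc2cc(OC)c(O)c([C@H](CO)[C@@H](O)c3ccc(O)c(OC)c3)c2)ccc1O | target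

**Step count**
Total: 17 steps. Longest linear sequence: 13 steps (steps 5, 6, 7 and 8–17, from vanillin through bromide 12).

**Steps most likely to fail**

Step 8 (three-component coupling). The sequence may stall at the enolate stage: benzylation can be slow in the presence of dithiane-derived aggregates, proton transfer can quench the enolate, or the trans selectivity at C3 can erode. The fallback separates the two bond formations. It sets out from dithiane 9 and butenolide 6: the lithio derivative 13 is added at −78 °C and the enolate is protonated with aqueous NH4Cl to give the Michael adduct (4R,5R)-4-[2-(4-tert-butyldimethylsilyloxy-3-methoxyphenyl)-1,3-dithian-2-yl]-5-[(1R,2S,5R)-menthyloxy]dihydrofuran-2(3H)-one F1. After purification, F1 is deprotonated with LiN(iPr)2 (THF, −78 °C) and alkylated with bromide 12 in the presence of DMPU. The electrophile should again enter trans to the C4 substituent, and the sequence comes back to the route at compound 15.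

Step 15 (catalytic allylboration). The bulky γ-aryl pinacol boronate may react too slowly under phosphoric acid catalysis, or the catalyst may discriminate the aldehyde faces poorly. The fallback gives up catalyst control in favour of separation. It sets out from boronate 25 and aldehyde 10: the uncatalysed thermal allylboration (toluene, 60 °C) should still pass through the closed chair and give only anti adducts, namely borate 26 and the pinacol borate of the (1S,2R) side-chain diastereomer F2. Hydrolytic work-up would give alcohol 27 together with the (1S,2R)-anti homoallylic alcohol F3. Because of the two lactone centres these are diastereomers; they would be separated by preparative HPLC and the side-chain configuration of each assigned by the modified Mosher method. The route is rejoined at compound 27.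

Step 14 (allylic borylation). Product 25 may couple with unreacted acetate 24 on palladium, or the electron-rich benzylic acetate may ionise and eliminate. The fallback builds the boronate by olefin metathesis. It sets out from aldehyde 22: Wittig methylenation (Ph3PCH3Br, KOtBu, THF, −78 → 0 °C) should give the styrene (3R,4R)-3-(4-benzyloxy-3-methoxybenzyl)-4-(4-benzyloxy-3-methoxy-5-vinylbenzyl)dihydrofuran-2(3H)-one F4. Cross-metathesis of F4 with allylboronic acid pinacol ester (second-generation Hoveyda–Grubbs catalyst, CH2Cl2, 40 °C) should give mainly the E-boronate, coming back to the route at compound 25.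

**Further compounds**
F1 | step 8 | (4R,5R)-4-[2-(4-tert-butyldimethylsilyloxy-3-methoxyphenyl)-1,3-dithian-2-yl]-5-[(1R,2S,5R)-menthyloxy]dihydrofuran-2(3H)-one | O=C1C[C@@H](C2(c3ccc(O[Si](C)(C)C(C)(C)C)c(OC)c3)SCCCS2)[C@H](O[C@@H]2C[C@H](C)CC[C@H]2C(C)C)O1
F2 | step 15 | pinacol borate ester of the (1S,2R)-anti homoallylic alcohol F3 | COc1cc(C[C@H]2C(=O)OC[C@@H]2Cc2cc(OC)c(OCc3ccccc3)c([C@@H](C=C)[C@H](OB3OC(C)(C)C(C)(C)O3)c3ccc(OCc4ccccc4)c(OC)c3)c2)ccc1OCc1ccccc1
F3 | step 15 | (3R,4R)-3-(4-benzyloxy-3-methoxybenzyl)-4-{4-benzyloxy-3-[(1S,2R)-1-(4-benzyloxy-3-methoxyphenyl)-1-hydroxybut-3-en-2-yl]-5-methoxybenzyl}dihydrofuran-2(3H)-one | COc1cc(C[C@H]2C(=O)OC[C@@H]2Cc2cc(OC)c(OCc3ccccc3)c([C@@H](C=C)[C@H](O)c3ccc(OCc4ccccc4)c(OC)c3)c2)ccc1OCc1ccccc1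
F4 | step 14 | (3R,4R)-3-(4-benzyloxy-3-methoxybenzyl)-4-(4-benzyloxy-3-methoxy-5-vinylbenzyl)dihydrofuran-2(3H)-one | COc1cc(C[C@H]2C(=O)OC[C@@H]2Cc2cc(OC)c(OCc3ccccc3)c(C=C)c2)ccc1OCc1ccccc1
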